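**Retrosynthetic overview**

1. The route rests on the quinone ring of the 2-aryl-5-hydroxy-7-methyl-1,4-naphthoquinone: its C2=C3 bond joins the aryl-bearing C2 to the unsubstituted C3, so the ring is opened there, with C4 and C3 traced to an acetyl group on C4a and C1 and C2 to an arylethynyl group on C8a.
2. Both aromatic halves come from one ketone, 1-(2-hydroxy-6-methoxy-4-methylphenyl)ethanone (5): its triflate is the ring A partner, and iodination, enaminone cyclisation and triflate carbonylation turn it into the 8-ethynylchromone-5-carboxylate.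
3. Ring order: pyranone ring of the chromone (step 5), Sonogashira union (step 11), gold closure of the carbocycle as a 1-silyloxynaphthalene (step 13), then oxidation at the free para carbon to the quinone.
4. The acid is carried as a benzyl ester, so that BCl3 removes it together with the peri methyl ether and no hydroxide meets the 2-unsubstituted chromone or the quinone.

Key step: step 13

Remark: the target has no stereocentre; rotation about the quinone–chromone bond is hindered, but the target carries no axial descriptor, so this axis is not controlled.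

**Route**

Step 1
Reactants: 1 3,5-dimethoxytoluene; 2 N-methoxy-N-methylacetamide
Product: 4 1-(2,6-dimethoxy-4-methylphenyl)ethanone, via aryllithium 3 (not isolated)
Conditions: n-BuLi, THF, 0 °C to rt; then 2, −78 °C to rt; 1 M HCl
Reagents that add atoms: none
Why: Directed ortho-lithiation should take place at the carbon flanked by both methoxy groups, and acylation of the aryllithium with the Weinreb amide stops at the ketone because the chelated tetrahedral adduct survives until work-up.

Step 2
Reactants: 4 1-(2,6-dimethoxy-4-methylphenyl)ethanone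
Product: 5 1-(2-hydroxy-6-methoxy-4-methylphenyl)ethanone
Conditions: BCl3 (1.1 equiv), CH2Cl2, −78 to 0 °C; H2O
Reagents that add atoms: none
Why: Carbonyl-directed Lewis acid demethylation cleaves one ortho methyl ether, and the boron chelate so formed should shield the second methoxy group from further cleavage.

Step 3
Reactants: 5 1-(2-hydroxy-6-methoxy-4-methylphenyl)ethanone
Product: 6 2-acetyl-3-methoxy-5-methylphenyl trifluoromethanesulfonate
Conditions: Tf2O, pyridine, CH2Cl2, 0 °C
Reagents that add atoms: trifluoromethanesulfonic anhydride, O=S(=O)(OS(=O)(=O)C(F)(F)F)C(F)(F)F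
Why: O-sulfonylation of the phenol gives the aryl triflate that serves as the ring A partner in the later Sonogashira coupling.

Step 4
Reactants: 5 1-(2-hydroxy-6-methoxy-4-methylphenyl)ethanone
Product: 7 1-(2-hydroxy-3-iodo-6-methoxy-4-methylphenyl)ethanone
Conditions: NIS, CF3CO2H (cat.), MeCN, 0 °C to rt
Reagents that add atoms: N-iodosuccinimide, O=C1CCC(=O)N1I
Why: Electrophilic aromatic iodination should go to C3, which is ortho to the chelated hydroxyl and para to the methoxy group and is less shielded than C5 beside the in-plane O-methyl group, as is the rule for 2-hydroxy-6-methoxyacetophenones with a 4-substituent.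

Step 5
Reactants: 7 1-(2-hydroxy-3-iodo-6-methoxy-4-methylphenyl)ethanone
Product: 9 8-iodo-5-methoxy-7-methyl-4H-chromen-4-one, via enaminone 8 (not isolated)
Conditions: Me2NCH(OMe)2, toluene, 100 °C; then conc. HCl, CH2Cl2, rt
Reagents that add atoms: N,N-dimethylformamide dimethyl acetal, COC(OC)N(C)C
Why: Condensation of the methyl ketone with the formamide acetal gives the enaminone, and acid then promotes addition of the only free hydroxyl (the one next to iodine) and loss of dimethylamine, the standard enaminone chromone synthesis, which places iodine at C8.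

Step 6
Reactants: 9 8-iodo-5-methoxy-7-methyl-4H-chromen-4-one
Product: 10 5-hydroxy-8-iodo-7-methyl-4H-chromen-4-one
Conditions: BCl3, CH2Cl2, −78 °C to rt; H2O
Reagents that add atoms: none
Why: The methyl ether peri to the C4 carbonyl is cleaved through a boron chelate, while the aryl iodide and the pyranone ring are inert to BCl3.

Step 7
Reactants: 10 5-hydroxy-8-iodo-7-methyl-4H-chromen-4-one; 11 ethynyltriisopropylsilane
Product: 12 5-hydroxy-7-methyl-8-[(triisopropylsilyl)ethynyl]-4H-chromen-4-one
Conditions: Pd(PPh3)2Cl2 (cat.), CuI (cat.), Et3N, THF, 50 °C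
Reagents that add atoms: none
Why: Sonogashira coupling at the only carbon–halogen bond should proceed because the sp partner tolerates the two ortho substituents, and the hydrogen-bonded phenol needs no protection.

Step 8
Reactants: 12 5-hydroxy-7-methyl-8-[(triisopropylsilyl)ethynyl]-4H-chromen-4-one
Product: 13 7-methyl-4-oxo-8-[(triisopropylsilyl)ethynyl]-4H-chromen-5-yl trifluoromethanesulfonate
Conditions: Tf2O, pyridine, CH2Cl2, 0 °C to rt
Reagents that add atoms: trifluoromethanesulfonic anhydride, O=S(=O)(OS(=O)(=O)C(F)(F)F)C(F)(F)F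
Why: O-sulfonylation of the 5-hydroxychromone turns the oxygen that directed the iodination into a leaving group for carbonylation, now that no aryl iodide is left to compete.

Step 9
Reactants: 13 7-methyl-4-oxo-8-[(triisopropylsilyl)ethynyl]-4H-chromen-5-yl trifluoromethanesulfonate
Product: 14 benzyl 7-methyl-4-oxo-8-[(triisopropylsilyl)ethynyl]-4H-chromene-5-carboxylate
Conditions: Pd(OAc)2 (cat.), dppp, Et3N, BnOH, CO (1 atm), DMF, 70 °C
Reagents that add atoms: carbon monoxide, [C-]#[O+]; benzyl alcohol, OCc1ccccc1
Why: Palladium-catalysed alkoxycarbonylation of the electron-poor aryl triflate (oxidative addition, CO insertion, alcoholysis) installs the ester carbon at C5, and the bulky silyl alkyne should be inert to the amine and the alcohol.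

Step 10
Reactants: 14 benzyl 7-methyl-4-oxo-8-[(triisopropylsilyl)ethynyl]-4H-chromene-5-carboxylate
Product: 15 benzyl 8-ethynyl-7-methyl-4-oxo-4H-chromene-5-carboxylate
Conditions: Bu4NF, AcOH, THF, 0 °C to rt
Reagents that add atoms: none
Why: Fluoride cleaves the C(sp)–Si bond, and the acetic acid buffer keeps basic fluoride from attacking C2 of the chromone.

Step 11
Reactants: 15 benzyl 8-ethynyl-7-methyl-4-oxo-4H-chromene-5-carboxylate; 6 2-acetyl-3-methoxy-5-methylphenyl trifluoromethanesulfonate
Product: 16 benzyl 8-[(2-acetyl-3-methoxy-5-methylphenyl)ethynyl]-7-methyl-4-oxo-4H-chromene-5-carboxylate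
Conditions: Pd(PPh3)2Cl2 (cat.), CuI (cat.), Et3N, DMF, 70 °C, slow addition of 15
Reagents that add atoms: none
Why: Sonogashira coupling of the aryl triflate, activated towards oxidative addition by its ortho acetyl group, joins the two halves at an sp carbon that is insensitive to the crowding around chromone C8.

Step 12
Reactants: 16 benzyl 8-[(2-acetyl-3-methoxy-5-methylphenyl)ethynyl]-7-methyl-4-oxo-4H-chromene-5-carboxylate
Product: 17 benzyl 8-{[2-(1-(tert-butyldimethylsilyloxy)ethenyl)-3-methoxy-5-methylphenyl]ethynyl}-7-methyl-4-oxo-4H-chromene-5-carboxylate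
Conditions: TBSOTf (1.3 equiv), Et3N (4 equiv), CH2Cl2, −78 to 0 °C; NaHCO3 work-up
Reagents that add atoms: tert-butyldimethylsilyl trifluoromethanesulfonate, CC(C)(C)[Si](C)(C)OS(=O)(=O)C(F)(F)F
Why: Soft enolisation of the only enolisable ketone gives the silyl enol ether, and the excess of amine, low temperature and slow addition of the triflate are meant to keep the chromone carbonyl from being held as a silyloxypyrylium ion.

Step 13
Reactants: 17 benzyl 8-{[2-(1-(tert-butyldimethylsilyloxy)ethenyl)-3-methoxy-5-methylphenyl]ethynyl}-7-methyl-4-oxo-4H-chromene-5-carboxylate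
Product: 18 benzyl 8-[4-(tert-butyldimethylsilyloxy)-5-methoxy-7-methylnaphthalen-2-yl]-7-methyl-4-oxo-4H-chromene-5-carboxylate
Conditions: Ph3PAuNTf2 (5 mol%), CH2Cl2, rt
Reagents that add atoms: none
Why: The monovalent gold cation binds the diaryl alkyne, and the terminal carbon of the enol ether (the future C3) adds anti to gold at the alkyne carbon that carries the chromone (the future C2), giving an aryl-gold silyloxocarbenium species. Loss of the C3 proton and protodeauration at C1 then give the aromatic 1-silyloxynaphthalene, so the step is an isomerisation without by-product. It is the known π-acid-catalysed carbocyclisation of silyl enol ethers of ortho-alkynyl aryl ketones to 1-silyloxynaphthalenes. The one new ring, the carbocycle that becomes the quinone ring, closes in the 6-endo-dig mode, and no stereocentre is formed. The step needs endo over 5-exo closure: the enol ether and alkyne are held ortho on a rigid benzene ring, and only the endo path ends in a naphthalene, whereas the exo path would give a strained alkylidene-indene. It also needs carbon and not oxygen to attack, which the silyl cap on the enol oxygen secures.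

Step 14
Reactants: 18 benzyl 8-[4-(tert-butyldimethylsilyloxy)-5-methoxy-7-methylnaphthalen-2-yl]-7-methyl-4-oxo-4H-chromene-5-carboxylate
Product: 19 benzyl 8-(4-hydroxy-5-methoxy-7-methylnaphthalen-2-yl)-7-methyl-4-oxo-4H-chromene-5-carboxylate
Conditions: Bu4NF, AcOH, THF, 0 °C
Reagents that add atoms: none
Why: Buffered fluoride cleaves the aryl silyl ether to the naphthol without exposing the chromone or the benzyl ester to base.

Step 15
Reactants: 19 benzyl 8-(4-hydroxy-5-methoxy-7-methylnaphthalen-2-yl)-7-methyl-4-oxo-4H-chromene-5-carboxylate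
Product: 20 benzyl 8-(5-methoxy-7-methyl-1,4-dioxo-1,4-dihydronaphthalen-2-yl)-7-methyl-4-oxo-4H-chromene-5-carboxylate
Conditions: (KO3S)2NO, KH2PO4, acetone/H2O, rt
Reagents that add atoms: potassium nitrosodisulfonate (KO3S)2NO, [K+].[K+].[O]N(S(=O)(=O)[O-])S(=O)(=O)[O-]
Why: In this Teuber oxidation one nitrosodisulfonate radical abstracts the phenolic hydrogen and a second couples at the free para carbon C1, whose adduct collapses to the 1,4-quinone, the normal course for 1-naphthols with an open 4-position.

Step 16
Reactants: 20 benzyl 8-(5-methoxy-7-methyl-1,4-dioxo-1,4-dihydronaphthalen-2-yl)-7-methyl-4-oxo-4H-chromene-5-carboxylate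
Product: 21 8-(5-hydroxy-7-methyl-1,4-dioxo-1,4-dihydronaphthalen-2-yl)-7-methyl-4-oxo-4H-chromene-5-carboxylic acid (target)
Conditions: BCl3 (excess), CH2Cl2, −78 °C to rt; H2O
Reagents that add atoms: none
Why: BCl3 cleaves the methyl ether peri to the quinone C4 carbonyl through a chelate and the benzyl ester by chloride attack at the benzylic carbon, so both protecting groups should fall in one Lewis acid step without any hydroxide.

**Compound list**

1 | 3,5-dimethoxytoluene | COc1cc(C)cc(OC)c1 | starting material
2 | N-methoxy-N-methylacetamide | CC(=O)N(C)OC | starting material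
3 | (2,6-dimethoxy-4-methylphenyl)lithium | [Li]c1c(OC)cc(C)cc1OC | intermediate
4 | 1-(2,6-dimethoxy-4-methylphenyl)ethanone | CC(=O)c1c(OC)cc(C)cc1OC | intermediate
5 | 1-(2-hydroxy-6-methoxy-4-methylphenyl)ethanone | CC(=O)c1c(O)cc(C)cc1OC | intermediate
6 | 2-acetyl-3-methoxy-5-methylphenyl trifluoromethanesulfonate | CC(=O)c1c(OC)cc(C)cc1OS(=O)(=O)C(F)(F)F | intermediate
7 | 1-(2-hydroxy-3-iodo-6-methoxy-4-methylphenyl)ethanone | CC(=O)c1c(O)c(I)c(C)cc1OC | intermediate
8 | (E)-3-(dimethylamino)-1-(2-hydroxy-3-iodo-6-methoxy-4-methylphenyl)prop-2-en-1-one | CN(C)/C=C/C(=O)c1c(O)c(I)c(C)cc1OC | intermediate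
9 | 8-iodo-5-methoxy-7-methyl-4H-chromen-4-one | COc1cc(C)c(I)c2occc(=O)c12 | intermediate
10 | 5-hydroxy-8-iodo-7-methyl-4H-chromen-4-one | Oc1cc(C)c(I)c2occc(=O)c12 | intermediate
11 | ethynyltriisopropylsilane | C#C[Si](C(C)C)(C(C)C)C(C)C | starting material
12 | 5-hydroxy-7-methyl-8-[(triisopropylsilyl)ethynyl]-4H-chromen-4-one | Oc1cc(C)c(C#C[Si](C(C)C)(C(C)C)C(C)C)c2occc(=O)c12 | intermediate
13 | 7-methyl-4-oxo-8-[(triisopropylsilyl)ethynyl]-4H-chromen-5-yl trifluoromethanesulfonate | Cc1cc(OS(=O)(=O)C(F)(F)F)c2c(=O)ccoc2c1C#C[Si](C(C)C)(C(C)C)C(C)C | intermediate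
14 | benzyl 7-methyl-4-oxo-8-[(triisopropylsilyl)ethynyl]-4H-chromene-5-carboxylate | Cc1cc(C(=O)OCc2ccccc2)c2c(=O)ccoc2c1C#C[Si](C(C)C)(C(C)C)C(C)C | intermediate
15 | benzyl 8-ethynyl-7-methyl-4-oxo-4H-chromene-5-carboxylate | C#Cc1c(C)cc(C(=O)OCc2ccccc2)c2c(=O)ccoc12 | intermediate
16 | benzyl 8-[(2-acetyl-3-methoxy-5-methylphenyl)ethynyl]-7-methyl-4-oxo-4H-chromene-5-carboxylate | CC(=O)c1c(OC)cc(C)cc1C#Cc1c(C)cc(C(=O)OCc2ccccc2)c2c(=O)ccoc12 | intermediate
17 | benzyl 8-{[2-(1-(tert-butyldimethylsilyloxy)ethenyl)-3-methoxy-5-methylphenyl]ethynyl}-7-methyl-4-oxo-4H-chromene-5-carboxylate | C=C(O[Si](C)(C)C(C)(C)C)c1c(OC)cc(C)cc1C#Cc1c(C)cc(C(=O)OCc2ccccc2)c2c(=O)ccoc12 | intermediate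
18 | benzyl 8-[4-(tert-butyldimethylsilyloxy)-5-methoxy-7-methylnaphthalen-2-yl]-7-methyl-4-oxo-4H-chromene-5-carboxylate | COc1cc(C)cc2cc(-c3c(C)cc(C(=O)OCc4ccccc4)c4c(=O)ccoc34)cc(O[Si](C)(C)C(C)(C)C)c12 | intermediate
19 | benzyl 8-(4-hydroxy-5-methoxy-7-methylnaphthalen-2-yl)-7-methyl-4-oxo-4H-chromene-5-carboxylate | COc1cc(C)cc2cc(-c3c(C)cc(C(=O)OCc4ccccc4)c4c(=O)ccoc34)cc(O)c12 | intermediate
20 | benzyl 8-(5-methoxy-7-methyl-1,4-dioxo-1,4-dihydronaphthalen-2-yl)-7-methyl-4-oxo-4H-chromene-5-carboxylate | COc1cc(C)cc2c1C(=O)C=C(c1c(C)cc(C(=O)OCc3ccccc3)c3c(=O)ccoc13)C2=O | intermediate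
21 | 8-(5-hydroxy-7-methyl-1,4-dioxo-1,4-dihydronaphthalen-2-yl)-7-methyl-4-oxo-4H-chromene-5-carboxylic acid | Cc1cc(O)c2c(c1)C(=O)C(c1c(C)cc(C(=O)O)c3c(=O)ccoc13)=CC2=O | target

**Step count and risks**

Total step count: 16. Longest linear sequence: 15 steps (steps 1, 2 and 4 to 16); step 3 is the one-step side branch to the ring A triflate.

Steps most likely to fail:

Step 13 (gold cyclisation). The ring may close in the 5-exo mode, or the silyl group may be lost before closure, so that the ketone oxygen and not carbon adds to the gold-bound alkyne. The fallback uses the carbanion in place of the π-acid and sets out from ketone 16. KN(SiMe3)2 (1.05 equiv) in THF at −78 to 0 °C should deprotonate the acetyl group, and the potassium enolate should add to the alkyne in the anionic 6-endo-dig mode known for 2-alkynylacetophenones. Proton transfer and tautomerisation give potassium 3-[5-(benzyloxycarbonyl)-7-methyl-4-oxo-4H-chromen-8-yl]-8-methoxy-6-methylnaphthalen-1-olate F1. Aqueous NH4Cl then gives naphthol 19, where the route is rejoined; steps 12 to 14 fall away.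

Step 4 (iodination). The iodonium may attack C5, para to the hydroxyl, in place of C3. The fallback sets out from 5 and uses that isomer by exchanging the roles of the two oxygens. The isomer 1-(6-hydroxy-3-iodo-2-methoxy-4-methylphenyl)ethanone F2 is coupled with 11 under the Sonogashira conditions of step 7 to 1-{6-hydroxy-2-methoxy-4-methyl-3-[(triisopropylsilyl)ethynyl]phenyl}ethanone F3. Its free hydroxyl is sulfonylated with Tf2O and pyridine to 2-acetyl-3-methoxy-5-methyl-4-[(triisopropylsilyl)ethynyl]phenyl trifluoromethanesulfonate F4. BCl3 then cleaves the remaining methyl ether, which lies between the acetyl group and the alkyne, to 2-acetyl-3-hydroxy-5-methyl-4-[(triisopropylsilyl)ethynyl]phenyl trifluoromethanesulfonate F5. The formamide acetal and then HCl close the pyranone on the hydroxyl beside the alkyne, through 2-[(E)-3-(dimethylamino)prop-2-enoyl]-3-hydroxy-5-methyl-4-[(triisopropylsilyl)ethynyl]phenyl trifluoromethanesulfonate F6. This gives chromenyl triflate 13, where the route is rejoined; steps 5 to 8 are replaced.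

Step 12 (silyl enol ether formation). TBSOTf may silylate the chromone carbonyl to a silyloxybenzopyrylium ion, to which the freshly formed enol ether can add at C2, so that 17 is consumed by oligomerisation. The fallback forms the enol ether before the chromone is present and sets out from triflate 6. TBSOTf and Et3N in CH2Cl2 give 2-[1-(tert-butyldimethylsilyloxy)ethenyl]-3-methoxy-5-methylphenyl trifluoromethanesulfonate F7. Sonogashira coupling of F7 with alkyne 15 (Pd(PPh3)2Cl2, CuI, Et3N, DMF, 70 °C, anhydrous) gives 17 directly, where the route is rejoined; the ketone 16 is bypassed.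

**Further compounds**

F1 | step 13 | potassium 3-[5-(benzyloxycarbonyl)-7-methyl-4-oxo-4H-chromen-8-yl]-8-methoxy-6-methylnaphthalen-1-olate | COc1cc(C)cc2cc(-c3c(C)cc(C(=O)OCc4ccccc4)c4c(=O)ccoc34)cc([O-])c12.[K+]
F2 | step 4 | 1-(6-hydroxy-3-iodo-2-methoxy-4-methylphenyl)ethanone | CC(=O)c1c(O)cc(C)c(I)c1OC
F3 | step 4 | 1-{6-hydroxy-2-methoxy-4-methyl-3-[(triisopropylsilyl)ethynyl]phenyl}ethanone | CC(=O)c1c(O)cc(C)c(C#C[Si](C(C)C)(C(C)C)C(C)C)c1OC
F4 | step 4 | 2-acetyl-3-methoxy-5-methyl-4-[(triisopropylsilyl)ethynyl]phenyl trifluoromethanesulfonate | CC(=O)c1c(OS(=O)(=O)C(F)(F)F)cc(C)c(C#C[Si](C(C)C)(C(C)C)C(C)C)c1OC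
F5 | step 4 | 2-acetyl-3-hydroxy-5-methyl-4-[(triisopropylsilyl)ethynyl]phenyl trifluoromethanesulfonate | CC(=O)c1c(OS(=O)(=O)C(F)(F)F)cc(C)c(C#C[Si](C(C)C)(C(C)C)C(C)C)c1O
F6 | step 4 | 2-[(E)-3-(dimethylamino)prop-2-enoyl]-3-hydroxy-5-methyl-4-[(triisopropylsilyl)ethynyl]phenyl trifluoromethanesulfonate | CN(C)/C=C/C(=O)c1c(OS(=O)(=O)C(F)(F)F)cc(C)c(C#C[Si](C(C)C)(C(C)C)C(C)C)c1O
F7 | step 12 | 2-[1-(tert-butyldimethylsilyloxy)ethenyl]-3-methoxy-5-methylphenyl trifluoromethanesulfonate | C=C(O[Si](C)(C)C(C)(C)C)c1c(OC)cc(C)cc1OS(=O)(=O)C(F)(F)F
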